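**Plan**

Numbering: carbocycle C1(=O), C2=C3, C4(Me), C5, C6(O of lactone), C7, C8(O-tigloyl), C9, C10(Me); lactone carbons C11(Me) and C12(=O); the furanone oxygen bridges C3 and C10.
Enabling feature: the C8 carbinol carbon is bonded to C7, the β-carbon of the C12 γ-lactone, so C7–C8 is the bond a C8 ketyl makes by adding to an α-methyl butenolide (C6–O–C12(=O)–C11(Me)=C7).
Cuts, in retrosynthetic order: the C8–O tiglate ester; C7–C8 (opens the ten-membered ring, removes the C7, C8 and C11 stereocentres); the butenolide C7=C11 (metathesis of a C6 methacrylate); the furanone O–C3 bond (hydroxy ynone); C1–C2 (acetylide plus Weinreb amide).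
Forward order: two chiral pieces are joined at C1–C2, then the furanone ring is closed, then the butenolide ring, then the ten-membered carbocycle, and the ester is put on last.
Stereochemistry: C10 from (R)-citramalic acid; C6 from (R)-5-(hydroxymethyl)dihydrofuran-2(3H)-one; C4 by enolate methylation anti to the C6 substituent; C7, C8 and C11 in the samarium step.

Key step: step 18

Remark: the side-chain double bond is taken as E (tigloyl) as drawn, and both chiral starting materials are taken as commercial single enantiomers.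

**Route**

Step 1
Reactants: 1 (R)-citramalic acid
Product: 2 2-[(4R)-2,2,4-trimethyl-5-oxo-1,3-dioxolan-4-yl]acetic acid
Conditions: Me2C(OMe)2, TsOH·H2O (cat.), acetone, rt
Reagents that add atoms: 2,2-dimethoxypropane, COC(C)(C)OC
Why: Acid-catalysed acetonide formation (transketalisation) ties the tertiary hydroxyl and its neighbouring carboxyl into the five-membered dioxolanone rather than the six-membered alternative, which leaves the CH2CO2H arm free and does not touch the quaternary centre.

Step 2
Reactants: 2 2-[(4R)-2,2,4-trimethyl-5-oxo-1,3-dioxolan-4-yl]acetic acid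
Product: 3 (5R)-5-(2-hydroxyethyl)-2,2,5-trimethyl-1,3-dioxolan-4-one
Conditions: BH3·THF, THF, 0 °C to rt; aqueous work-up
Reagents that add atoms: none
Why: Borane reduction is chemoselective for the free carboxylic acid (through the acyloxyborane) over the dioxolanone ester, and the neutral product is silylated without delay to forestall translactonisation.

Step 3
Reactants: 3 (5R)-5-(2-hydroxyethyl)-2,2,5-trimethyl-1,3-dioxolan-4-one
Product: 4 (5R)-5-{2-[tert-butyl(diphenyl)silyl]oxyethyl}-2,2,5-trimethyl-1,3-dioxolan-4-one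
Conditions: TBDPSCl, imidazole, CH2Cl2, 0 °C to rt
Reagents that add atoms: tert-butyl(chloro)diphenylsilane, CC(C)(C)[Si](Cl)(c1ccccc1)c1ccccc1
Why: Imidazole-promoted silylation of the primary alcohol gives a robust ether that masks the future C8 oxygen until the aldehyde is needed.

Step 4
Reactants: 4 (5R)-5-{2-[tert-butyl(diphenyl)silyl]oxyethyl}-2,2,5-trimethyl-1,3-dioxolan-4-one
Product: 5 (2R)-4-[tert-butyl(diphenyl)silyl]oxy-2-hydroxy-N-methoxy-N,2-dimethylbutanamide
Conditions: MeNH(OMe)·HCl, i-PrMgCl, THF, −20 to 0 °C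
Reagents that add atoms: N,O-dimethylhydroxylamine hydrochloride, CNOC.Cl
Why: Aminolysis of the activated dioxolanone ester by the magnesium amide (Weinreb amide formation) releases acetone and frees the tertiary hydroxyl that will become the furanone oxygen.

Step 5
Reactants: 6 (5R)-5-(hydroxymethyl)dihydrofuran-2(3H)-one
Product: 7 (2R)-5-oxotetrahydrofuran-2-carbaldehyde
Conditions: Dess–Martin periodinane, CH2Cl2, 0 °C to rt
Reagents that add atoms: none
Why: Dess–Martin oxidation gives the aldehyde under base-free conditions so that the oxygen-bearing stereocentre (the future C6) is not epimerised, and the crude aldehyde is used directly.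

Step 6
Reactants: 7 (2R)-5-oxotetrahydrofuran-2-carbaldehyde
Product: 8 (5R)-5-vinyldihydrofuran-2(3H)-one
Conditions: Ph3PCH3Br, KN(SiMe3)2, THF, −78 to 0 °C
Reagents that add atoms: methyltriphenylphosphonium bromide, C[P+](c1ccccc1)(c1ccccc1)c1ccccc1.[Br-]
Why: Wittig methylenation is selective for the aldehyde over the far less electrophilic lactone carbonyl, and the preformed ylide at low temperature limits enolisation next to the stereocentre.

Step 7
Reactants: 8 (5R)-5-vinyldihydrofuran-2(3H)-one
Product: 10 (3S,5R)-3-methyl-5-vinyldihydrofuran-2(3H)-one, via lithium enolate 9 (not isolated)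
Conditions: LiN(i-Pr)2, THF, −78 °C; MeI, −78 to −40 °C
Reagents that add atoms: iodomethane, CI
Why: Lactone enolate alkylation, in which iodomethane should approach the planar enolate on the face anti to the C5 vinyl group (1,3-induction) to set the trans 3S methyl centre (the future C4), the minor cis isomer being removed by chromatography.

Step 8
Reactants: 10 (3S,5R)-3-methyl-5-vinyldihydrofuran-2(3H)-one
Product: 11 (3S,5R)-3-methyl-5-vinyltetrahydrofuran-2-ol (anomer mixture)
Conditions: i-Bu2AlH, CH2Cl2, −78 °C; Rochelle salt work-up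
Reagents that add atoms: none
Why: Partial reduction of the lactone stops at the lactol because the tetrahedral aluminate is stable at −78 °C.

Step 9
Reactants: 11 (3S,5R)-3-methyl-5-vinyltetrahydrofuran-2-ol
Product: 12 (3R,5S)-5-methylhept-1-en-6-yn-3-ol
Conditions: dimethyl (1-diazo-2-oxopropyl)phosphonate, K2CO3, MeOH, 0 °C to rt
Reagents that add atoms: dimethyl (1-diazo-2-oxopropyl)phosphonate, COP(=O)(OC)C(=[N+]=[N-])C(C)=O
Why: Seyferth–Gilbert homologation with the Ohira–Bestmann reagent acts on the open hydroxy aldehyde tautomer of the lactol and gives the terminal alkyne, the mild carbonate base being expected to leave the α-methyl centre intact.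

Step 10
Reactants: 12 (3R,5S)-5-methylhept-1-en-6-yn-3-ol
Product: 13 triethyl{[(3R,5S)-5-methylhept-1-en-6-yn-3-yl]oxy}silane
Conditions: TESCl, imidazole, CH2Cl2, 0 °C
Reagents that add atoms: chlorotriethylsilane, CC[Si](Cl)(CC)CC
Why: Silylation blocks the C6 hydroxyl, which would otherwise add 5-exo to the ynone, with a group that mild acid removes in the presence of the TBDPS ether.

Step 11
Reactants: 13 triethyl{[(3R,5S)-5-methylhept-1-en-6-yn-3-yl]oxy}silane; 5 (2R)-4-[tert-butyl(diphenyl)silyl]oxy-2-hydroxy-N-methoxy-N,2-dimethylbutanamide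
Product: 16 (3R,7S,9R)-1-[tert-butyl(diphenyl)silyl]oxy-3-hydroxy-3,7-dimethyl-9-(triethylsilyloxy)undec-10-en-5-yn-4-one, via lithium acetylide 14 (not isolated), via chloromagnesium alkoxide 15 (not isolated)
Conditions: 13, n-BuLi, THF, −78 °C; 5 pre-treated with i-PrMgCl (THF, −20 °C); −78 to 0 °C; cold aq NH4Cl
Reagents that add atoms: none
Why: Weinreb ketone synthesis, in which the acetylide adds once to the amide and the chelated tetrahedral intermediate survives until the quench, while prior conversion of the tertiary hydroxyl into its magnesium alkoxide keeps it from protonating the acetylide.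

Step 12
Reactants: 16 (3R,7S,9R)-1-[tert-butyl(diphenyl)silyl]oxy-3-hydroxy-3,7-dimethyl-9-(triethylsilyloxy)undec-10-en-5-yn-4-one
Product: 18 (2R)-2-{2-[tert-butyl(diphenyl)silyl]oxyethyl}-2-methyl-5-[(2S,4R)-4-(triethylsilyloxy)hex-5-en-2-yl]furan-3(2H)-one, via enaminone 17 (not isolated)
Conditions: Et2NH, EtOH, rt
Reagents that add atoms: none
Why: Conjugate addition of diethylamine to the ynone gives an enaminone whose C3 is attacked by the tertiary hydroxyl with loss of the amine (addition–elimination) to close the 3(2H)-furanone, and since the amine adds faster than it can isomerise the ynone the C4 centre should be kept.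

Step 13
Reactants: 18 (2R)-2-{2-[tert-butyl(diphenyl)silyl]oxyethyl}-2-methyl-5-[(2S,4R)-4-(triethylsilyloxy)hex-5-en-2-yl]furan-3(2H)-one
Product: 19 (2R)-2-{2-[tert-butyl(diphenyl)silyl]oxyethyl}-5-[(2S,4R)-4-hydroxyhex-5-en-2-yl]-2-methylfuran-3(2H)-one
Conditions: PPTS (cat.), MeOH–CH2Cl2, 0 °C to rt
Reagents that add atoms: none
Why: Acid-catalysed methanolysis cleaves the secondary triethylsilyl ether far faster than the primary TBDPS ether, and the vinylogous ester is stable to this mild acid.

Step 14
Reactants: 19 (2R)-2-{2-[tert-butyl(diphenyl)silyl]oxyethyl}-5-[(2S,4R)-4-hydroxyhex-5-en-2-yl]-2-methylfuran-3(2H)-one; 20 methacryloyl chloride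
Product: 21 (3R,5S)-5-[(5R)-5-{2-[tert-butyl(diphenyl)silyl]oxyethyl}-5-methyl-4-oxo-4,5-dihydrofuran-2-yl]hex-1-en-3-yl 2-methylprop-2-enoate
Conditions: 20, Et3N, DMAP (cat.), CH2Cl2, 0 °C
Reagents that add atoms: methacryloyl chloride (compound 20), C=C(C)C(=O)Cl
Why: DMAP-catalysed acylation of the secondary allylic alcohol installs C11, C12 and the C11 methyl as the metathesis partner without touching the C6 configuration.

Step 15
Reactants: 21 (3R,5S)-5-[(5R)-5-{2-[tert-butyl(diphenyl)silyl]oxyethyl}-5-methyl-4-oxo-4,5-dihydrofuran-2-yl]hex-1-en-3-yl 2-methylprop-2-enoate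
Product: 22 (5R)-5-{(2S)-2-[(5R)-5-{2-[tert-butyl(diphenyl)silyl]oxyethyl}-5-methyl-4-oxo-4,5-dihydrofuran-2-yl]propyl}-3-methylfuran-2(5H)-one
Conditions: second-generation Grubbs catalyst (H2IMes)(PCy3)Cl2Ru=CHPh (5 mol %), toluene (0.005 M), 80 °C
Reagents that add atoms: none
Why: Ring-closing metathesis starts at the monosubstituted vinyl group and closes onto the methacrylate to give the α-methyl butenolide (C7=C11) with loss of ethene, the trisubstituted electron-poor furanone alkene being inert.

Step 16
Reactants: 22 (5R)-5-{(2S)-2-[(5R)-5-{2-[tert-butyl(diphenyl)silyl]oxyethyl}-5-methyl-4-oxo-4,5-dihydrofuran-2-yl]propyl}-3-methylfuran-2(5H)-one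
Product: 23 (5R)-5-{(2S)-2-[(5R)-5-(2-hydroxyethyl)-5-methyl-4-oxo-4,5-dihydrofuran-2-yl]propyl}-3-methylfuran-2(5H)-one
Conditions: HF·pyridine, pyridine, THF, 0 °C to rt
Reagents that add atoms: none
Why: Buffered fluoride desilylation frees the C8 alcohol without the basic conditions that could deprotonate the acidic γ-position (C6) of the butenolide.

Step 17
Reactants: 23 (5R)-5-{(2S)-2-[(5R)-5-(2-hydroxyethyl)-5-methyl-4-oxo-4,5-dihydrofuran-2-yl]propyl}-3-methylfuran-2(5H)-one
Product: 24 2-[(2R)-2-methyl-5-{(2S)-1-[(2R)-4-methyl-5-oxo-2,5-dihydrofuran-2-yl]propan-2-yl}-3-oxo-2,3-dihydrofuran-2-yl]acetaldehyde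
Conditions: Dess–Martin periodinane, NaHCO3, CH2Cl2, 0 °C
Reagents that add atoms: none
Why: Dess–Martin oxidation gives the C8 aldehyde without amine base, which matters because the aldehyde carries the furanone oxygen in the β-position and could lose it by elimination, so it is used at once.

Step 18
Reactants: 24 2-[(2R)-2-methyl-5-{(2S)-1-[(2R)-4-methyl-5-oxo-2,5-dihydrofuran-2-yl]propan-2-yl}-3-oxo-2,3-dihydrofuran-2-yl]acetaldehyde
Product: 26 (4S,6R,7R,8S,10R,11S)-8-hydroxy-1-oxo-3,10-epoxygermacr-2-en-12,6-olide (numbering of the plan), via samarium enolate 25 (not isolated)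
Conditions: SmI2 (3 equiv), THF–MeOH (4:1), 0 °C, slow addition of 24 (final 0.002 M)
Reagents that add atoms: none
Why: SmI2 (divalent samarium) transfers one electron to the C8 aldehyde of 24, the nucleophilic ketyl adds to C7, the electron-poor β-carbon of the butenolide, a second electron turns the C11 radical into the trivalent samarium enolate 25, and methanol protonates it at C11. The closest known reaction type is the SmI2 ketyl–olefin (aldehyde–enoate) reductive cyclisation, well established for five- to eight-membered rings and applied here to a larger ring, which is the main uncertainty. The one ring closed is the ten-membered carbocycle C1–C10, by a 10-exo-trig closure in which the preformed furanone and butenolide rings leave only five freely rotating bonds between C7 and C8. C7 follows from the C6 stereocentre, the ketyl attacking the butenolide face anti to the C5 chain so that the lactone becomes trans-fused, and C8 follows from the transition state in which H8 lies over the butenolide ring, C9 points to the C6 side as the tether demands and the samarium-bound oxygen lies on the C11/C12 side where the metal can also bind the lactone carbonyl, an arrangement that corresponds to 8S. C11 follows from delivery of the proton by methanol bound to that samarium to the enolate face syn to C8, which places the methyl anti to C8, the all-trans and thermodynamically preferred arrangement usually seen when enolates of trans-fused germacranolide lactones are protonated. The step needs chemoselective reduction of the aldehyde, secured by leaving out strongly activating additives so that neither the butenolide nor the vinylogous ester of the furanone is reduced, and cyclisation faster than pinacol coupling or over-reduction, favoured by slow addition at high dilution and by furanone C3 being a donor-deactivated and geometrically strained acceptor.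

Step 19
Reactants: 26 (4S,6R,7R,8S,10R,11S)-8-hydroxy-1-oxo-3,10-epoxygermacr-2-en-12,6-olide; 27 tiglic acid
Product: 29 (4S,6R,7S,8S,10R,11S)-1-oxo-8-[(E)-2-methylbut-2-enoyl]oxy-3,10-epoxygermacr-2-en-12,6-olide (CNP0235937.1), via mixed anhydride 28 (not isolated)
Conditions: 27, 2,4,6-Cl3C6H2COCl, Et3N, toluene, rt; then 26, DMAP, toluene, rt
Reagents that add atoms: tiglic acid (compound 27), C/C=C(\C)C(=O)O
Why: Yamaguchi esterification transfers the tigloyl group from the mixed anhydride through the acylpyridinium to the hindered C8 hydroxyl with retention at C8, and the E acid is the stable geometric isomer so the double bond should not scramble.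

**Compound list**

1 | (R)-citramalic acid | C[C@@](O)(CC(=O)O)C(=O)O | starting material
2 | 2-[(4R)-2,2,4-trimethyl-5-oxo-1,3-dioxolan-4-yl]acetic acid | C[C@]1(CC(=O)O)OC(C)(C)OC1=O | intermediate
3 | (5R)-5-(2-hydroxyethyl)-2,2,5-trimethyl-1,3-dioxolan-4-one | C[C@]1(CCO)OC(C)(C)OC1=O | intermediate
4 | (5R)-5-{2-[tert-butyl(diphenyl)silyl]oxyethyl}-2,2,5-trimethyl-1,3-dioxolan-4-one | C[C@]1(CCO[Si](c2ccccc2)(c2ccccc2)C(C)(C)C)OC(C)(C)OC1=O | intermediate
5 | (2R)-4-[tert-butyl(diphenyl)silyl]oxy-2-hydroxy-N-methoxy-N,2-dimethylbutanamide | C[C@@](O)(CCO[Si](c1ccccc1)(c1ccccc1)C(C)(C)C)C(=O)N(C)OC | intermediate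
6 | (5R)-5-(hydroxymethyl)dihydrofuran-2(3H)-one | OC[C@H]1CCC(=O)O1 | starting material
7 | (2R)-5-oxotetrahydrofuran-2-carbaldehyde | O=C[C@H]1CCC(=O)O1 | intermediate
8 | (5R)-5-vinyldihydrofuran-2(3H)-one | C=C[C@H]1CCC(=O)O1 | intermediate
9 | lithium enolate of 8, lithium (5R)-5-vinyl-4,5-dihydrofuran-2-olate | [Li+].[O-]C1=CC[C@H](C=C)O1 | intermediate
10 | (3S,5R)-3-methyl-5-vinyldihydrofuran-2(3H)-one | O=C1[C@@H](C)C[C@H](C=C)O1 | intermediate
11 | (3S,5R)-3-methyl-5-vinyltetrahydrofuran-2-ol (anomer mixture) | OC1[C@@H](C)C[C@H](C=C)O1 | intermediate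
12 | (3R,5S)-5-methylhept-1-en-6-yn-3-ol | C#C[C@@H](C)C[C@@H](O)C=C | intermediate
13 | triethyl{[(3R,5S)-5-methylhept-1-en-6-yn-3-yl]oxy}silane | C#C[C@@H](C)C[C@@H](O[Si](CC)(CC)CC)C=C | intermediate
14 | lithium acetylide of 13 | [Li+].[C-]#C[C@@H](C)C[C@@H](O[Si](CC)(CC)CC)C=C | intermediate
15 | chloromagnesium alkoxide of 5 | C[C@@](O[Mg]Cl)(CCO[Si](c1ccccc1)(c1ccccc1)C(C)(C)C)C(=O)N(C)OC | intermediate
16 | (3R,7S,9R)-1-[tert-butyl(diphenyl)silyl]oxy-3-hydroxy-3,7-dimethyl-9-(triethylsilyloxy)undec-10-en-5-yn-4-one | C[C@@](O)(CCO[Si](c1ccccc1)(c1ccccc1)C(C)(C)C)C(=O)C#C[C@@H](C)C[C@@H](O[Si](CC)(CC)CC)C=C | intermediate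
17 | (3R,7S,9R)-1-[tert-butyl(diphenyl)silyl]oxy-6-(diethylamino)-3-hydroxy-3,7-dimethyl-9-(triethylsilyloxy)undeca-5,10-dien-4-one (enaminone, alkene geometry undefined) | C[C@@](O)(CCO[Si](c1ccccc1)(c1ccccc1)C(C)(C)C)C(=O)C=C(N(CC)CC)[C@@H](C)C[C@@H](O[Si](CC)(CC)CC)C=C | intermediate
18 | (2R)-2-{2-[tert-butyl(diphenyl)silyl]oxyethyl}-2-methyl-5-[(2S,4R)-4-(triethylsilyloxy)hex-5-en-2-yl]furan-3(2H)-one | C[C@]1(CCO[Si](c2ccccc2)(c2ccccc2)C(C)(C)C)OC(=CC1=O)[C@@H](C)C[C@@H](O[Si](CC)(CC)CC)C=C | intermediate
19 | (2R)-2-{2-[tert-butyl(diphenyl)silyl]oxyethyl}-5-[(2S,4R)-4-hydroxyhex-5-en-2-yl]-2-methylfuran-3(2H)-one | C[C@]1(CCO[Si](c2ccccc2)(c2ccccc2)C(C)(C)C)OC(=CC1=O)[C@@H](C)C[C@@H](O)C=C | intermediate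
20 | methacryloyl chloride | C=C(C)C(=O)Cl | starting material
21 | (3R,5S)-5-[(5R)-5-{2-[tert-butyl(diphenyl)silyl]oxyethyl}-5-methyl-4-oxo-4,5-dihydrofuran-2-yl]hex-1-en-3-yl 2-methylprop-2-enoate | C[C@]1(CCO[Si](c2ccccc2)(c2ccccc2)C(C)(C)C)OC(=CC1=O)[C@@H](C)C[C@@H](OC(=O)C(C)=C)C=C | intermediate
22 | (5R)-5-{(2S)-2-[(5R)-5-{2-[tert-butyl(diphenyl)silyl]oxyethyl}-5-methyl-4-oxo-4,5-dihydrofuran-2-yl]propyl}-3-methylfuran-2(5H)-one | C[C@]1(CCO[Si](c2ccccc2)(c2ccccc2)C(C)(C)C)OC(=CC1=O)[C@@H](C)C[C@H]1OC(=O)C(C)=C1 | intermediate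
23 | (5R)-5-{(2S)-2-[(5R)-5-(2-hydroxyethyl)-5-methyl-4-oxo-4,5-dihydrofuran-2-yl]propyl}-3-methylfuran-2(5H)-one | C[C@]1(CCO)OC(=CC1=O)[C@@H](C)C[C@H]1OC(=O)C(C)=C1 | intermediate
24 | 2-[(2R)-2-methyl-5-{(2S)-1-[(2R)-4-methyl-5-oxo-2,5-dihydrofuran-2-yl]propan-2-yl}-3-oxo-2,3-dihydrofuran-2-yl]acetaldehyde | O=CC[C@@]1(C)OC(=CC1=O)[C@@H](C)C[C@H]1OC(=O)C(C)=C1 | intermediate
25 | samarium enolate, the bis(diiodosamarium) C8 alkoxide and C12 enolate of 26 | I[Sm](I)O[C@H]1C[C@@]2(C)OC(=CC2=O)[C@@H](C)C[C@H]2OC(O[Sm](I)I)=C(C)[C@H]12 | intermediate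
26 | (4S,6R,7R,8S,10R,11S)-8-hydroxy-1-oxo-3,10-epoxygermacr-2-en-12,6-olide | O[C@H]1C[C@@]2(C)OC(=CC2=O)[C@@H](C)C[C@H]2OC(=O)[C@@H](C)[C@H]12 | intermediate
27 | tiglic acid, (E)-2-methylbut-2-enoic acid | C/C=C(\C)C(=O)O | starting material
28 | (E)-2-methylbut-2-enoic 2,4,6-trichlorobenzoic anhydride | C/C=C(\C)C(=O)OC(=O)c1c(Cl)cc(Cl)cc1Cl | intermediate
29 | (4S,6R,7S,8S,10R,11S)-1-oxo-8-[(E)-2-methylbut-2-enoyl]oxy-3,10-epoxygermacr-2-en-12,6-olide (CNP0235937.1) | C/C=C(\C)C(=O)O[C@H]1C[C@@]2(C)OC(=CC2=O)[C@@H](C)C[C@H]2OC(=O)[C@@H](C)[C@H]12 | target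

**Step count and risks**

Total steps: 19. Longest linear sequence: 15 (steps 5 to 10, then 11 to 19).

Steps most likely to fail:

1. Step 18. What may go wrong: the ketyl may be reduced further or dimerise before the slow ten-membered closure; closure through the alternative conformation with C9 anti to C6 would invert C8; protonation of the enolate from the C6 side would invert C11. Fallback (sets out from 19, returns at 26): the alcohol 19 would be acylated with 2-(bromomethyl)acryloyl chloride (pyridine, CH2Cl2, −20 °C) to the 2-(bromomethyl)acrylate F1. Ring-closing metathesis with the second-generation Grubbs catalyst would give the 3-(bromomethyl)butenolide F2, HF·pyridine the primary alcohol F3, and Dess–Martin periodinane the bromo aldehyde F4. CrCl2 (divalent chromium) in THF at high dilution would then convert the allylic bromide into an allylchromium species that attacks the C8 aldehyde through C7 (intramolecular Nozaki–Hiyama–Kishi allylation, the usual way to close germacranolide rings), giving the 8-hydroxy α-methylene lactone F5. Conjugate reduction of the exocyclic methylene with NaBH4 in MeOH at 0 °C, which in trans-fused lactones of this class places the C11 methyl anti to C8, would return the route to 26.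

2. Step 7. What may go wrong: poor facial selectivity in the methylation, because a vinyl group is only a modest shield, and some double alkylation. Fallback (sets out from 6, returns at 10): 6 would be silylated (TBDPSCl, imidazole) to the silyl ether F6, whose bulky silyloxymethyl group should steer the LiN(i-Pr)2/MeI methylation cleanly to the trans lactone F7. HF·pyridine would give the alcohol F8, Dess–Martin oxidation the aldehyde F9, and Wittig methylenation with Ph3P=CH2 would give 10.

3. Step 11. What may go wrong: sluggish addition to the amide that carries a neighbouring alkoxide, with proton transfer returning alkyne 13, and conjugate addition of the liberated hydroxylamine to the ynone during the quench. Fallback (sets out from 4 and 13, returns at 16): the lithium acetylide 14 would be added at −78 °C directly to the dioxolanone 4, which is an activated ester; the tetrahedral alkoxide is held until a cold acidic quench, where the hemiketal collapses with loss of acetone to the hydroxy ynone 16, so no new compound arises (F0).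

Further compounds
F1 | step 18 | (3R,5S)-5-[(5R)-5-{2-[tert-butyl(diphenyl)silyl]oxyethyl}-5-methyl-4-oxo-4,5-dihydrofuran-2-yl]hex-1-en-3-yl 2-(bromomethyl)prop-2-enoate | C[C@]1(CCO[Si](c2ccccc2)(c2ccccc2)C(C)(C)C)OC(=CC1=O)[C@@H](C)C[C@@H](OC(=O)C(=C)CBr)C=C
F2 | step 18 | (5R)-3-(bromomethyl)-5-{(2S)-2-[(5R)-5-{2-[tert-butyl(diphenyl)silyl]oxyethyl}-5-methyl-4-oxo-4,5-dihydrofuran-2-yl]propyl}furan-2(5H)-one | C[C@]1(CCO[Si](c2ccccc2)(c2ccccc2)C(C)(C)C)OC(=CC1=O)[C@@H](C)C[C@H]1OC(=O)C(CBr)=C1
F3 | step 18 | (5R)-3-(bromomethyl)-5-{(2S)-2-[(5R)-5-(2-hydroxyethyl)-5-methyl-4-oxo-4,5-dihydrofuran-2-yl]propyl}furan-2(5H)-one | C[C@]1(CCO)OC(=CC1=O)[C@@H](C)C[C@H]1OC(=O)C(CBr)=C1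
F4 | step 18 | 2-[(2R)-5-{(2S)-1-[(2R)-4-(bromomethyl)-5-oxo-2,5-dihydrofuran-2-yl]propan-2-yl}-2-methyl-3-oxo-2,3-dihydrofuran-2-yl]acetaldehyde | O=CC[C@@]1(C)OC(=CC1=O)[C@@H](C)C[C@H]1OC(=O)C(CBr)=C1
F5 | step 18 | (4S,6R,7R,8S,10R)-8-hydroxy-1-oxo-3,10-epoxygermacra-2,11(13)-dien-12,6-olide | O[C@H]1C[C@@]2(C)OC(=CC2=O)[C@@H](C)C[C@H]2OC(=O)C(=C)[C@H]12
F6 | step 7 | (5R)-5-{[tert-butyl(diphenyl)silyl]oxymethyl}dihydrofuran-2(3H)-one | CC(C)(C)[Si](OC[C@H]1CCC(=O)O1)(c1ccccc1)c1ccccc1
F7 | step 7 | (3S,5R)-5-{[tert-butyl(diphenyl)silyl]oxymethyl}-3-methyldihydrofuran-2(3H)-one | O=C1[C@@H](C)C[C@H](CO[Si](c2ccccc2)(c2ccccc2)C(C)(C)C)O1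
F8 | step 7 | (3S,5R)-5-(hydroxymethyl)-3-methyldihydrofuran-2(3H)-one | O=C1[C@@H](C)C[C@H](CO)O1
F9 | step 7 | (2R,4S)-4-methyl-5-oxotetrahydrofuran-2-carbaldehyde | O=C1[C@@H](C)C[C@H](C=O)O1
F0 | step 11 | none | none
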